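**Retrosynthetic overview**

1. Feature: C2 of ring A (the =CH2 carbon, a ketone until late) and the oxygen-bearing C5' of ring B are 1,5-related across the vicinal quaternary carbons C1–C1'. This is the pattern left by a de Mayo reaction ([2+2] photocycloaddition, then retro-aldol).
2. Target ⇒ acylation of O5' with silyl-protected caffeic acid ⇒ dienol 17 ⇒ (Wittig at C2, CBS reduction at C5') enone 15 ⇒ (aldol condensation C4'→C3', ring B) keto aldehyde 13 ⇒ (ozonolysis) diketone 11.
3. 11 ⇒ intramolecular de Mayo reaction of 1,3-diketone 9: C2–C1 and C6'–C1' are formed and C2–C6' is cleaved, so ring A and both quaternary centres come from one tetrasubstituted alkene.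
4. 9 ⇒ Claisen condensation of methyl ketone 7 with ethyl propanoate; 7 ⇒ two copper-catalysed allylic couplings on (E)-1,4-dibromo-2,3-dimethylbut-2-ene (2).
5. Ring order: ring A (step 6), then ring B (step 8).

Key step: step 6

Remark: the target locants (C1–C5 in ring A, C1'–C6' in ring B) are used for all intermediates; 9 reacts through its chelated enol/diketonate, and its E geometry is not transferred to the product.
Remark: t-Bu-BOX is 2,2'-(propane-2,2-diyl)bis(4-tert-butyl-4,5-dihydro-1,3-oxazole); the enantiomer that leads to 11 must be assigned from the sense of induction in the first experiment.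

**Route**

Step 1
Reactants: 1 2,3-dimethylbuta-1,3-diene
Product: 2 (E)-1,4-dibromo-2,3-dimethylbut-2-ene
Conditions: Br2 (1.0 equiv), CH2Cl2, −20 °C; crystallisation from pentane
Reagents that add atoms: bromine, BrBr
Why: Electrophilic 1,4-addition of bromine to the diene under thermodynamic control should give the crystalline E dibromide, which fixes the geometry of the future C1=C1' alkene; no stereocentre is formed.

Step 2
Reactants: 3 2-(2-bromoethyl)-2-methyl-1,3-dioxolane; 2 (E)-1,4-dibromo-2,3-dimethylbut-2-ene (3 equiv)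
Product: 5 2-[(E)-6-bromo-4,5-dimethylhex-4-en-1-yl]-2-methyl-1,3-dioxolane, via Grignard reagent 4 (not isolated)
Conditions: Mg, THF, 25 °C; then 2 (3 equiv), Li2CuCl4 (3 mol%), THF, −40 → 0 °C
Reagents that add atoms: none
Why: Copper-catalysed coupling of an alkyl Grignard reagent with an allylic bromide should go at the primary α carbon, since γ attack would have to build a quaternary carbon; the threefold excess of 2 holds double substitution down and is recovered, and the ketal masks the future C2 carbonyl.

Step 3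
Reactants: 5 2-[(E)-6-bromo-4,5-dimethylhex-4-en-1-yl]-2-methyl-1,3-dioxolane
Product: 6 2-[(E)-4,5-dimethylocta-4,7-dien-1-yl]-2-methyl-1,3-dioxolane
Conditions: CH2=CHMgBr (1.5 equiv), CuI (10 mol%), THF, −30 °C → rt
Reagents that add atoms: vinylmagnesium bromide, C=C[Mg]Br
Why: A second copper-catalysed allylic substitution, now with a vinyl Grignard reagent, should again go at the α carbon and give the skipped diene with the E alkene unchanged; the vinyl group is the masked C3' aldehyde.

Step 4
Reactants: 6 2-[(E)-4,5-dimethylocta-4,7-dien-1-yl]-2-methyl-1,3-dioxolane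
Product: 7 (E)-6,7-dimethyldeca-6,9-dien-2-one
Conditions: 1 M HCl, THF, rt
Reagents that add atoms: water, O
Why: Acid-catalysed ketal hydrolysis frees the methyl ketone, while the isolated alkenes should not react with dilute acid at room temperature.

Step 5
Reactants: 7 (E)-6,7-dimethyldeca-6,9-dien-2-one; 8 ethyl propanoate (2 equiv)
Product: 9 (E)-8,9-dimethyldodeca-8,11-diene-3,5-dione
Conditions: NaH (2.5 equiv), THF, 0 °C → reflux; then 1 M HCl
Reagents that add atoms: none
Why: Crossed Claisen condensation: the sodium enolate of the methyl ketone is acylated by the ester at the methyl carbon (the future C6'), the usual site for methyl alkyl ketones, and the equilibrium is drawn to the product by formation of the sodium diketonate.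

Step 6
Reactants: 9 (E)-8,9-dimethyldodeca-8,11-diene-3,5-dione
Product: 11 (2R)-2-methyl-2-[(4S)-4-methyl-6-oxooct-1-en-4-yl]cyclopentan-1-one, via cyclobutanol photoadduct 10 (not isolated)
Conditions: Zn(OTf)2 (30 mol%), t-Bu-BOX (33 mol%, enantiomer chosen for the configuration of 11), 2,6-lutidine (30 mol%), CH2Cl2 (5 mM), −40 °C, hν (313 nm), Ar; then aq. NH4Cl
Reagents that add atoms: none
Why: Proposed new method: the closest known reactions are the uncatalysed, racemic intramolecular de Mayo reaction of 1,3-diketone enols, the [2+2] photocycloaddition of 1,3-diketonatoboron difluorides to alkenes, and enone [2+2] photocycloadditions controlled by chiral Lewis acids through selective excitation of the bound substrate; new is control of the enol face, reasoned thus: 9 is held by Zn(OTf)2/t-Bu-BOX as a tetrahedral O,O'-diketonate whose π–π* band is expected at longer wavelength than that of the free hydrogen-bonded enol, so that 313 nm light should excite mainly the bound substrate. The excited chelate bonds first from C2 to C1 (5-exo closure of ring A through the C3–C5 tether, the usual 1,5 mode), and the 1,4-biradical then joins C6' to C1' to close the four-membered ring of the cis-fused bicyclo[3.2.0]heptane 10 (straight, not crossed, adduct). The zinc aldolate of 10 is a strained cyclobutanol β to the C5' carbonyl and should open by retro-aldol cleavage of C2–C6', and the zinc enolate so formed is protonated by the far more acidic 9 (or by lutidinium triflate), which releases 11 and reloads the catalyst. C1 is set in the first bond formation by the ligand, one tert-butyl group of which lies over one face of the chelate at its C2 end, and C1' is set when the biradical closes with the longer C2' allyl chain on the convex face beside the C1 methyl group and the C1' methyl group on the concave face under ring A; the E geometry of the alkene is not transferred and the C6' centre of 10 is lost in the fragmentation. The step needs regioselectivity, secured by the three-carbon tether that lets the alkene reach only C2 and only in the straight sense, enantioface selectivity, which rests on the ligand, and exo placement of the allyl group, for which the substrate offers only the difference between CH2R and CH3, so that some C1' epimer is expected and would be removed by chromatography at 15.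

Step 7
Reactants: 11 (2R)-2-methyl-2-[(4S)-4-methyl-6-oxooct-1-en-4-yl]cyclopentan-1-one
Product: 13 (3S)-3-methyl-3-[(1R)-1-methyl-2-oxocyclopentyl]-5-oxoheptanal, via secondary ozonide 12 (not isolated)
Conditions: O3, CH2Cl2, −78 °C; then Me2S, −78 °C → rt
Reagents that add atoms: ozone, [O-][O+]=O
Why: Ozonolysis (Criegee mechanism) with reductive work-up cleaves the only C=C bond to the C3' aldehyde; the two ketones do not react and the quaternary centres cannot epimerise.

Step 8
Reactants: 13 (3S)-3-methyl-3-[(1R)-1-methyl-2-oxocyclopentyl]-5-oxoheptanal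
Product: 15 (5S)-2,5-dimethyl-5-[(1R)-1-methyl-2-oxocyclopentyl]cyclohex-2-en-1-one, via aldol adduct 14 (not isolated)
Conditions: p-TsOH·H2O (10 mol%), toluene, 80 °C
Reagents that add atoms: none
Why: Acid-catalysed intramolecular aldol condensation: the enol of the ethyl ketone adds through C4' to the aldehyde C3' (six-membered ring B) and loss of water gives the conjugated 2-methylcyclohexenone, whereas the other aldol modes would give four-membered rings, bridged aldols that cannot dehydrate and revert, or need attack on the neopentyl C2 ketone.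

Step 9
Reactants: 15 (5S)-2,5-dimethyl-5-[(1R)-1-methyl-2-oxocyclopentyl]cyclohex-2-en-1-one
Product: 16 (2R)-2-[(1S,5S)-5-hydroxy-1,4-dimethylcyclohex-3-en-1-yl]-2-methylcyclopentan-1-one
Conditions: (R)-Me-CBS oxazaborolidine [(3aR)-1-methyl-3,3-diphenyltetrahydro-1H,3H-pyrrolo[1,2-c][1,3,2]oxazaborole] (0.5 equiv), catecholborane (1.5 equiv), toluene, −78 °C; then MeOH, aq. NaOH
Reagents that add atoms: none
Why: Corey–Bakshi–Shibata reduction: the oxazaborolidine binds the enone oxygen on the side of the small C6'H2 flank and delivers hydride to one face under reagent control, the (R) catalyst giving the (S) carbinol at C5' as for other 2-substituted cyclohexenones, while the C2 ketone between a quaternary and a methylene carbon should be too hindered to react at −78 °C.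

Step 10
Reactants: 16 (2R)-2-[(1S,5S)-5-hydroxy-1,4-dimethylcyclohex-3-en-1-yl]-2-methylcyclopentan-1-one
Product: 17 (1S,5S)-2,5-dimethyl-5-[(1S)-1-methyl-2-methylidenecyclopentyl]cyclohex-2-en-1-ol
Conditions: Ph3PCH3Br (5 equiv), KOtBu (5 equiv), toluene, 90 °C
Reagents that add atoms: methyltriphenylphosphonium bromide, C[P+](c1ccccc1)(c1ccccc1)c1ccccc1.[Br-]
Why: Wittig methylenation with excess ylide at elevated temperature is the usual way to methylenate neopentyl ketones; the C5' hydroxyl is carried as its potassium alkoxide and no stereocentre is touched.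

Step 11
Reactants: 18 caffeic acid
Product: 20 (E)-3-[3,4-bis(tert-butyldimethylsilyloxy)phenyl]prop-2-enoic acid, via tris-silylated caffeic acid 19 (not isolated)
Conditions: TBSCl (3.5 equiv), imidazole (7 equiv), DMF, rt; then AcOH/THF/H2O (3:1:1), rt
Reagents that add atoms: tert-butyldimethylsilyl chloride, CC(C)(C)[Si](C)(C)Cl
Why: Silylation of both phenols and the acid, followed by selective hydrolysis of the labile silyl ester, should give the acid with the catechol masked as silyl ethers that fluoride removes at the end.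

Step 12
Reactants: 17 (1S,5S)-2,5-dimethyl-5-[(1S)-1-methyl-2-methylidenecyclopentyl]cyclohex-2-en-1-ol; 20 (E)-3-[3,4-bis(tert-butyldimethylsilyloxy)phenyl]prop-2-enoic acid
Product: 21 (1S,5S)-2,5-dimethyl-5-[(1S)-1-methyl-2-methylidenecyclopentyl]cyclohex-2-en-1-yl (E)-3-[3,4-bis(tert-butyldimethylsilyloxy)phenyl]prop-2-enoate
Conditions: EDC·HCl (1.5 equiv), DMAP (0.3 equiv), CH2Cl2, 0 °C → rt
Reagents that add atoms: none
Why: Steglich esterification (carbodiimide, DMAP) acylates O5' with retention at C5', and the E geometry of the cinnamate is kept.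

Step 13
Reactants: 21 (1S,5S)-2,5-dimethyl-5-[(1S)-1-methyl-2-methylidenecyclopentyl]cyclohex-2-en-1-yl (E)-3-[3,4-bis(tert-butyldimethylsilyloxy)phenyl]prop-2-enoate
Product: 22 (1S,5S)-2,5-dimethyl-5-[(1S)-1-methyl-2-methylidenecyclopentyl]cyclohex-2-en-1-yl (E)-3-(3,4-dihydroxyphenyl)prop-2-enoate (CNP0268865.1)
Conditions: HF·pyridine, pyridine, THF, 0 °C → rt
Reagents that add atoms: none
Why: Buffered fluoride cleaves the two aryl silyl ethers and should leave the allylic ester, both alkenes and the three stereocentres untouched.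

**Compound list**

1 | 2,3-dimethylbuta-1,3-diene | CC(=C)C(C)=C | starting material
2 | (E)-1,4-dibromo-2,3-dimethylbut-2-ene | BrC/C(C)=C(C)/CBr | intermediate
3 | 2-(2-bromoethyl)-2-methyl-1,3-dioxolane | CC1(CCBr)OCCO1 | starting material
4 | [2-(2-methyl-1,3-dioxolan-2-yl)ethyl]magnesium bromide | CC1(CC[Mg]Br)OCCO1 | intermediate (not isolated)
5 | 2-[(E)-6-bromo-4,5-dimethylhex-4-en-1-yl]-2-methyl-1,3-dioxolane | CC1(CCC/C(C)=C(C)/CBr)OCCO1 | intermediate
6 | 2-[(E)-4,5-dimethylocta-4,7-dien-1-yl]-2-methyl-1,3-dioxolane | CC1(CCC/C(C)=C(C)/CC=C)OCCO1 | intermediate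
7 | (E)-6,7-dimethyldeca-6,9-dien-2-one | CC(=O)CCC/C(C)=C(C)/CC=C | intermediate
8 | ethyl propanoate | CCC(=O)OCC | starting material
9 | (E)-8,9-dimethyldodeca-8,11-diene-3,5-dione (reacts as its chelated enol) | CCC(=O)CC(=O)CCC/C(C)=C(C)/CC=C | intermediate
10 | 1-[(1R,5R,6S)-1-hydroxy-5,6-dimethyl-6-(prop-2-en-1-yl)bicyclo[3.2.0]heptan-7-yl]propan-1-one (cis-fused; 1-OH and 5-CH3 cis; allyl exo, cis to 5-CH3; C7 epimers) | CCC(=O)C1[C@]2(O)CCC[C@]2(C)[C@@]1(C)CC=C | intermediate (not isolated)
11 | (2R)-2-methyl-2-[(4S)-4-methyl-6-oxooct-1-en-4-yl]cyclopentan-1-one | O=C1CCC[C@]1(C)[C@@](C)(CC=C)CC(=O)CC | intermediate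
12 | (2R)-2-methyl-2-[(2S)-2-methyl-4-oxo-1-(1,2,4-trioxolan-3-yl)hexan-2-yl]cyclopentan-1-one (trioxolane C3 epimers) | O=C1CCC[C@]1(C)[C@@](C)(CC1OCOO1)CC(=O)CC | intermediate (not isolated)
13 | (3S)-3-methyl-3-[(1R)-1-methyl-2-oxocyclopentyl]-5-oxoheptanal | O=C1CCC[C@]1(C)[C@@](C)(CC=O)CC(=O)CC | intermediate
14 | (5S)-3-hydroxy-2,5-dimethyl-5-[(1R)-1-methyl-2-oxocyclopentyl]cyclohexan-1-one (C2 and C3 epimers) | O=C1CCC[C@]1(C)[C@@]1(C)CC(O)C(C)C(=O)C1 | intermediate (not isolated)
15 | (5S)-2,5-dimethyl-5-[(1R)-1-methyl-2-oxocyclopentyl]cyclohex-2-en-1-one | O=C1CCC[C@]1(C)[C@@]1(C)CC=C(C)C(=O)C1 | intermediate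
16 | (2R)-2-[(1S,5S)-5-hydroxy-1,4-dimethylcyclohex-3-en-1-yl]-2-methylcyclopentan-1-one | O=C1CCC[C@]1(C)[C@@]1(C)CC=C(C)[C@@H](O)C1 | intermediate
17 | (1S,5S)-2,5-dimethyl-5-[(1S)-1-methyl-2-methylidenecyclopentyl]cyclohex-2-en-1-ol | C=C1CCC[C@]1(C)[C@@]1(C)CC=C(C)[C@@H](O)C1 | intermediate
18 | caffeic acid, (E)-3-(3,4-dihydroxyphenyl)prop-2-enoic acid | OC(=O)/C=C/c1ccc(O)c(O)c1 | starting material
19 | tert-butyldimethylsilyl (E)-3-[3,4-bis(tert-butyldimethylsilyloxy)phenyl]prop-2-enoate | CC(C)(C)[Si](C)(C)OC(=O)/C=C/c1ccc(O[Si](C)(C)C(C)(C)C)c(O[Si](C)(C)C(C)(C)C)c1 | intermediate (not isolated)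
20 | (E)-3-[3,4-bis(tert-butyldimethylsilyloxy)phenyl]prop-2-enoic acid | OC(=O)/C=C/c1ccc(O[Si](C)(C)C(C)(C)C)c(O[Si](C)(C)C(C)(C)C)c1 | intermediate
21 | (1S,5S)-2,5-dimethyl-5-[(1S)-1-methyl-2-methylidenecyclopentyl]cyclohex-2-en-1-yl (E)-3-[3,4-bis(tert-butyldimethylsilyloxy)phenyl]prop-2-enoate | C=C1CCC[C@]1(C)[C@@]1(C)CC=C(C)[C@@H](OC(=O)/C=C/c2ccc(O[Si](C)(C)C(C)(C)C)c(O[Si](C)(C)C(C)(C)C)c2)C1 | intermediate
22 | (1S,5S)-2,5-dimethyl-5-[(1S)-1-methyl-2-methylidenecyclopentyl]cyclohex-2-en-1-yl (E)-3-(3,4-dihydroxyphenyl)prop-2-enoate | C=C1CCC[C@]1(C)[C@@]1(C)CC=C(C)[C@@H](OC(=O)/C=C/c2ccc(O)c(O)c2)C1 | target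

**Step count**

Total: 13 steps. Longest linear sequence: 12 steps (1 → 22 through steps 1–10, 12 and 13); step 11 prepares the side-chain acid.

**Steps most likely to fail**

Step 6 (proposed new method). The chiral Lewis acid may discriminate the two faces of the chelate only weakly, or the uncatalysed reaction of free enol and slow catalyst turnover may erode the selectivity. Closure of the biradical with the C1' methyl group on the convex face would in addition give the C1' epimer. The fallback uses known chemistry, a racemic photoreaction followed by resolution through a reagent-controlled reduction; it sets out from 9 and returns at 16.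
- 9 is irradiated as its free enol without additive (Pyrex-filtered medium-pressure mercury lamp, cyclohexane, rt), the known racemic intramolecular de Mayo reaction.
- Through 10 and its enantiomer 1-[(1S,5S,6R)-1-hydroxy-5,6-dimethyl-6-(prop-2-en-1-yl)bicyclo[3.2.0]heptan-7-yl]propan-1-one F1, this should give 11 together with its enantiomer (2S)-2-methyl-2-[(4R)-4-methyl-6-oxooct-1-en-4-yl]cyclopentan-1-one F2.
- The racemate is taken through steps 7 and 8 as written. Beside 12 to 15 there form the ozonide (2S)-2-methyl-2-[(2R)-2-methyl-4-oxo-1-(1,2,4-trioxolan-3-yl)hexan-2-yl]cyclopentan-1-one F3, the keto aldehyde (3R)-3-methyl-3-[(1S)-1-methyl-2-oxocyclopentyl]-5-oxoheptanal F4, the aldol adduct (5R)-3-hydroxy-2,5-dimethyl-5-[(1S)-1-methyl-2-oxocyclopentyl]cyclohexan-1-one F5 and the enone (5R)-2,5-dimethyl-5-[(1S)-1-methyl-2-oxocyclopentyl]cyclohex-2-en-1-one F6.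
- Step 9 with the (R) catalyst then serves as the resolution: reagent control should make C5' (S) in both series, so 15 gives 16 and F6 gives the diastereomer (2S)-2-[(1R,5S)-5-hydroxy-1,4-dimethylcyclohex-3-en-1-yl]-2-methylcyclopentan-1-one F7.
- 16 and F7 differ in the relative configuration of C5' and C1' and are separated by chromatography; the route continues from 16.

Step 9. The reagent has to deliver hydride to the ring face that carries the axial C1' methyl group, so catalyst and substrate may be a mismatched pair and the facial selectivity at C5' poor. The fallback sets the opposite configuration and inverts it during esterification; it sets out from 15 and returns at 21.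
- 15 is reduced with the enantiomeric (S)-Me-CBS oxazaborolidine and catecholborane (the matched pair) to (2R)-2-[(1S,5R)-5-hydroxy-1,4-dimethylcyclohex-3-en-1-yl]-2-methylcyclopentan-1-one F8.
- F8 is methylenated as in step 10 to (1R,5S)-2,5-dimethyl-5-[(1S)-1-methyl-2-methylidenecyclopentyl]cyclohex-2-en-1-ol F9.
- F9 is esterified with acid 20 under Mitsunobu conditions (PPh3, DIAD, toluene, 0 °C), which inverts C5' and gives 21 directly.

Step 10. The basic ylide may enolise the neopentyl C2 ketone toward C3 instead of adding to it, so that conversion stalls. The fallback protects O5' and uses a non-basic titanium carbene; it sets out from 16 and returns at 17.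
- O5' is silylated (TESCl, imidazole, DMF, rt) to (2R)-2-[(1S,5S)-1,4-dimethyl-5-(triethylsilyloxy)cyclohex-3-en-1-yl]-2-methylcyclopentan-1-one F10.
- The ketone is methylenated by Petasis olefination with Cp2TiMe2 (toluene, 70 °C) to triethyl{[(1S,5S)-2,5-dimethyl-5-[(1S)-1-methyl-2-methylidenecyclopentyl]cyclohex-2-en-1-yl]oxy}silane F11.
- TBAF in THF frees 17.

**Further compounds**

F1 | step 6 | 1-[(1S,5S,6R)-1-hydroxy-5,6-dimethyl-6-(prop-2-en-1-yl)bicyclo[3.2.0]heptan-7-yl]propan-1-one (enantiomer of 10) | CCC(=O)C1[C@@]2(O)CCC[C@@]2(C)[C@]1(C)CC=C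
F2 | step 6 | (2S)-2-methyl-2-[(4R)-4-methyl-6-oxooct-1-en-4-yl]cyclopentan-1-one (enantiomer of 11) | O=C1CCC[C@@]1(C)[C@](C)(CC=C)CC(=O)CC
F3 | step 6 | (2S)-2-methyl-2-[(2R)-2-methyl-4-oxo-1-(1,2,4-trioxolan-3-yl)hexan-2-yl]cyclopentan-1-one (enantiomer of 12) | O=C1CCC[C@@]1(C)[C@](C)(CC1OCOO1)CC(=O)CC
F4 | step 6 | (3R)-3-methyl-3-[(1S)-1-methyl-2-oxocyclopentyl]-5-oxoheptanal (enantiomer of 13) | O=C1CCC[C@@]1(C)[C@](C)(CC=O)CC(=O)CC
F5 | step 6 | (5R)-3-hydroxy-2,5-dimethyl-5-[(1S)-1-methyl-2-oxocyclopentyl]cyclohexan-1-one (enantiomer of 14) | O=C1CCC[C@@]1(C)[C@]1(C)CC(O)C(C)C(=O)C1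
F6 | step 6 | (5R)-2,5-dimethyl-5-[(1S)-1-methyl-2-oxocyclopentyl]cyclohex-2-en-1-one (enantiomer of 15) | O=C1CCC[C@@]1(C)[C@]1(C)CC=C(C)C(=O)C1
F7 | step 6 | (2S)-2-[(1R,5S)-5-hydroxy-1,4-dimethylcyclohex-3-en-1-yl]-2-methylcyclopentan-1-one | O=C1CCC[C@@]1(C)[C@]1(C)CC=C(C)[C@@H](O)C1
F8 | step 9 | (2R)-2-[(1S,5R)-5-hydroxy-1,4-dimethylcyclohex-3-en-1-yl]-2-methylcyclopentan-1-one | O=C1CCC[C@]1(C)[C@@]1(C)CC=C(C)[C@H](O)C1
F9 | step 9 | (1R,5S)-2,5-dimethyl-5-[(1S)-1-methyl-2-methylidenecyclopentyl]cyclohex-2-en-1-ol | C=C1CCC[C@]1(C)[C@@]1(C)CC=C(C)[C@H](O)C1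
F10 | step 10 | (2R)-2-[(1S,5S)-1,4-dimethyl-5-(triethylsilyloxy)cyclohex-3-en-1-yl]-2-methylcyclopentan-1-one | O=C1CCC[C@]1(C)[C@@]1(C)CC=C(C)[C@@H](O[Si](CC)(CC)CC)C1
F11 | step 10 | triethyl{[(1S,5S)-2,5-dimethyl-5-[(1S)-1-methyl-2-methylidenecyclopentyl]cyclohex-2-en-1-yl]oxy}silane | C=C1CCC[C@]1(C)[C@@]1(C)CC=C(C)[C@@H](O[Si](CC)(CC)CC)C1
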